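**Strategy.** The route rests on the bond joining the two adjacent ring-fusion methines, C16 (allylic, next to quaternary C4) and C7 (bearing the methylidene carbon C8), which is common to the cyclopentane and the eleven-membered ring. It is made by an intramolecular enone–allylsilane [2+2] photocycloaddition of a monocyclic 4,4-disubstituted cyclohexenone: one irradiation closes the cyclopentane and a temporary cyclobutane (C15–C8), fixing the all-cis C4/C16/C7 triad. The step exploits the 1,5-diene C1=C15–C16–C7–C8=C19 of the target: Lewis-acid opening of the silylmethylcyclobutane unveils the methylidene and the C1 enol, whose triflate closes the eleven-membered ring at C1–C14 by a Nozaki–Hiyama–Kishi reaction.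

Key step: step 19

Numbering remark: late intermediates carry trinervitane numbers: C1 (ring sp2 carbon bearing C14), C2 and C3 (acetoxy carbons), C4 (quaternary, C18 methyl), C5, C6, C7 (CH bearing C8), C8 (=C19H2), C9, C10, C11 (OH), C12 (C20 methyl), C13, C14 (OH), C15 (C17 methyl), C16 (ring-fusion CH). The target is (2R,3R,4S,7R,11S,12R,14S,16S).

Assumption: centres that are destroyed later (sulfoxide sulfur, C6 of 12, the epoxide carbons of 16, the carbinol carbon of 17 and 29, C8 of 31) are carried as mixtures and left undefined in the SMILES; boron and chromium alkoxides that are only hydrolysed on aqueous work-up are not listed as separate intermediates, and work-up reagents are not tracked.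

**Cyclohexenone core from quinic acid**

Step 1
Reactants: 1 (−)-quinic acid
Product: 3 methyl quinate 4,5-O-butane-2,3-diacetal (BDA), via methyl quinate 2 (not isolated)
Conditions: butane-2,3-dione, HC(OMe)3, MeOH, camphorsulfonic acid (cat.), reflux
Reagents that add atoms: butane-2,3-dione, CC(=O)C(C)=O; methanol, CO
Why: One-pot Fischer esterification and butane-2,3-diacetal protection, in which only the trans-diequatorial 4,5-diol can bridge to the trans-fused dioxane and the anomeric effect fixes both new acetal carbons (axial OMe, S,S), leaving 1-OH and 3-OH free.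

Step 2
Reactants: 3 BDA-protected methyl quinate
Product: 5 BDA-protected 3-hydroxycyclohexanone, via triol 4 (not isolated)
Conditions: NaBH4, MeOH, 0 °C to rt; then NaIO4, SiO2, CH2Cl2/H2O, rt
Reagents that add atoms: none
Why: NaBH4 reduces the α-hydroxy ester to the 1,2-diol and Malaprade (periodate) glycol cleavage then excises the former carboxyl carbon as formaldehyde to give the ketone, with no stereocentre created.

Step 3
Reactants: 5 β-hydroxy ketone
Product: 7 (4R,5R)-4,5-dihydroxycyclohex-2-enone BDA acetal, via mesylate 6 (not isolated)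
Conditions: MsCl, Et3N, CH2Cl2, 0 °C to rt
Reagents that add atoms: none
Why: Mesylation of the free 3-OH and E1cB elimination give the conjugated enone, while the other β-oxygen is held equatorial in the dioxane, orthogonal to the enolate, and is not expelled.

Step 4
Reactants: 7 enone
Product: 8 2-iodo enone
Conditions: I2, pyridine, CH2Cl2, rt
Reagents that add atoms: iodine, [I][I]
Why: Pyridine-mediated α-iodination of the enone (conjugate addition of pyridine, iodination of the enolate, elimination) places iodine on C2 without touching the acetal.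

Step 5
Reactants: 8 2-iodo enone
Product: 9 (4R,5R)-4,5-dihydroxy-2-methylcyclohex-2-enone BDA acetal
Conditions: Me4Sn, Pd2(dba)3 (cat.), AsPh3, CuI, N-methylpyrrolidone, 60 °C
Reagents that add atoms: tetramethylstannane, C[Sn](C)(C)C
Why: Stille coupling of the α-iodoenone installs the future C17 methyl under neutral conditions that spare the base-sensitive β-alkoxy ketone.

Step 6
Reactants: 9 2-methyl enone; 10 phenyl vinyl sulfoxide
Product: 12 6-[2-(phenylsulfinyl)ethyl] enone (C6 and sulfur epimers), via lithium dienolate 11 (not isolated)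
Conditions: LiN(i-Pr)2, THF, −78 °C; then 10, −78 to −30 °C; NH4Cl
Reagents that add atoms: none
Why: Kinetic α′-deprotonation gives the cross-conjugated lithium dienolate, which adds in a Michael reaction to the vinyl sulfoxide (a vinyl cation equivalent); the new C6 and sulfur centres are inconsequential because C6 is re-enolised and sulfur is expelled later.

Step 7
Reactants: 12 sulfinylethyl enone
Product: 14 6-methyl-6-[2-(phenylsulfinyl)ethyl] enone (6R; sulfur epimers), via lithium enolate 13 (not isolated)
Conditions: LiN(i-Pr)2, THF/DMPU, −78 °C; then MeI, −78 to −40 °C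
Reagents that add atoms: iodomethane, CI
Why: Enolate C-alkylation creates the quaternary centre (C4 of the target): on the conformationally locked trans-fused half-chair MeI should enter axially, anti to the pseudo-axial H-5 and away from the axial methoxy of the dioxane, so the methyl ends cis to O-5 and the two-carbon arm trans.

Step 8
Reactants: 14 quaternary sulfoxide
Product: 15 (4R,5R,6R)-6-ethenyl-4,5-dihydroxy-2,6-dimethylcyclohex-2-enone BDA acetal
Conditions: toluene, CaCO3, 110 °C
Reagents that add atoms: none
Why: Thermal syn-elimination of the sulfoxide, whose only β-hydrogens sit on the arm, unveils the vinyl group on the quaternary carbon.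

Step 9
Reactants: 15 vinyl enone
Product: 16 2,3-epoxy ketone (epoxide diastereomers)
Conditions: H2O2 (30 % aq.), NaOH (cat.), MeOH, 0 °C
Reagents that add atoms: hydrogen peroxide, OO
Why: Weitz–Scheffer nucleophilic epoxidation of the enone leaves the isolated vinyl group alone, and the face of epoxidation is irrelevant because that carbon becomes the C1 carbonyl.

Step 10
Reactants: 16 epoxy ketone
Product: 17 4-ethenyl-2,4-dimethylcyclohex-2-ene-1,5,6-triol 5,6-BDA acetal (4S,5R,6R; C1 epimers)
Conditions: N2H4·H2O, AcOH (cat.), MeOH, 0 °C to rt, degassed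
Reagents that add atoms: none
Why: Wharton transposition (hydrazone, then loss of N2 from the alkenyl diazene) moves oxygen to the former β-carbon and the alkene next to the quaternary carbon, giving the C1 carbinol and the C15=C16 alkene as an inconsequential epimer mixture.

**Side chain (C7–C14)**

Step 11
Reactants: 18 pent-4-yn-1-ol
Product: 19 pent-4-ynal
Conditions: Dess–Martin periodinane, NaHCO3, CH2Cl2, 0 °C to rt
Reagents that add atoms: none
Why: Dess–Martin oxidation takes the primary alcohol to the aldehyde without affecting the alkyne.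

Step 12
Reactants: 19 pent-4-ynal; 20 (E)-crotylboronic acid pinacol ester
Product: 21 (3R,4S)-3-methyloct-1-en-7-yn-4-ol
Conditions: (R)-TRIP [(R)-3,3′-bis(2,4,6-triisopropylphenyl)-BINOL hydrogen phosphate] (5 mol %), 4 Å molecular sieves, toluene, −30 °C; aqueous work-up
Reagents that add atoms: none
Why: Chiral phosphoric acid-catalysed crotylboration through a closed chair (Zimmerman–Traxler) transition state, in which the (E)-boronate gives the anti methyl/hydroxy pair and the (R)-catalyst is chosen to direct addition to the Re face of the aldehyde, setting C12 (R) and C11 (S) of the target.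

Step 13
Reactants: 21 homoallylic alcohol
Product: 22 TBDPS ether of 21
Conditions: t-BuPh2SiCl, imidazole, DMF, rt
Reagents that add atoms: tert-butyl(chloro)diphenylsilane, CC(C)(C)[Si](Cl)(c1ccccc1)c1ccccc1
Why: Silylation of the secondary alcohol with a group that should survive base, aqueous acid and Lewis acid until the last step.

Step 14
Reactants: 22 silyl ether
Product: 24 (Z)-alkenyl iodide carrying the allylsilane, via alkenylcopper 23 (not isolated)
Conditions: Me3SiCH2MgCl, CuBr·SMe2, Et2O/Me2S, −40 to −10 °C; then I2, THF, −60 °C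
Reagents that add atoms: (trimethylsilyl)methylmagnesium chloride, C[Si](C)(C)C[Mg]Cl; iodine, [I][I]
Why: Normant carbocupration adds the silylmethylcopper syn across the terminal alkyne (carbon to the internal, copper to the terminal position) and iodinolysis with retention gives the (Z)-iodide with C19 in place.

Step 15
Reactants: 24 alkenyl iodide
Product: 26 (3R,4S,7Z)-4-(tert-butyldiphenylsilyloxy)-8-iodo-3-methyl-7-[(trimethylsilyl)methyl]oct-7-en-1-ol, via alkylborane 25 (not isolated)
Conditions: 9-BBN, THF, 0 °C to rt; then NaOH (aq.), H2O2, 0 °C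
Reagents that add atoms: hydrogen peroxide, OO
Why: Hydroboration–oxidation with the bulky borane is selective for the monosubstituted alkene and gives the anti-Markovnikov primary alcohol (future C14).

Step 16
Reactants: 26 primary alcohol
Product: 27 TBS ether of 26
Conditions: t-BuMe2SiCl, imidazole, CH2Cl2, rt
Reagents that add atoms: tert-butyl(chloro)dimethylsilane, CC(C)(C)[Si](C)(C)Cl
Why: Silyl protection of the primary alcohol, chosen so that it falls off together with the BDA group in step 21.

**Union, key step and endgame**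

Step 17
Reactants: 17 vinyl cyclohexenol; 27 alkenyl iodide
Product: 29 coupled allylic alcohol (C1 epimers), via alkylborane 28 (not isolated)
Conditions: 9-BBN (2.5 equiv), THF, rt; then 27, Pd(dppf)Cl2 (5 mol %), AsPh3, Cs2CO3, DMF/H2O, rt
Reagents that add atoms: none
Why: Chemoselective hydroboration of the vinyl group (the hindered ring alkene is inert) and B-alkyl Suzuki–Miyaura coupling with retention of alkene geometry join the two halves at C6–C7.

Step 18
Reactants: 29 allylic alcohol
Product: 30 (4S,5R,6S)-enone carrying the C5–C14 chain with its (Z)-allylsilane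
Conditions: Dess–Martin periodinane, NaHCO3, CH2Cl2, 0 °C
Reagents that add atoms: none
Why: Dess–Martin oxidation converges both carbinol epimers on the enone chromophore for the photoreaction.

Step 19
Reactants: 30 enone–allylsilane
Product: 31 cyclobutane photoadduct (C8 epimers)
Conditions: hν (350 nm, Pyrex), degassed CH2Cl2 (5 mM), 0 °C
Reagents that add atoms: none
Why: Excitation (n→π*) and intersystem crossing give the enone triplet, whose β-carbon C16 bonds to the near alkene carbon C7, and after spin inversion the C15/C8 1,4-biradical collapses to the cyclobutane. The closest known reaction type is the intramolecular enone–olefin [2+2] photocycloaddition of 4-(3-alkenyl)cyclohex-2-enones used in photocycloaddition–fragmentation sequences. The cyclopentane (C4–C5–C6–C7–C16) closes in the 5-exo mode demanded by the rule of five and the four-membered ring (C15–C16–C7–C8) by radical recombination. C16 is fixed by the tether, which can only reach the enone face syn to the C4 arm (cis-hydrindane, H-16 cis to the C18 methyl), and C7 by the obligatory cis fusion of the bicyclo[3.2.0] unit, which holds C8 cis to C15; C15 follows from the cis six/four fusion and C8 is left as a mixture because it is destroyed in step 20. The step needs straight rather than crossed regiochemistry, secured by the three-atom tether, and ring closure of the biradical in preference to hydrogen transfer or lumiketone rearrangement, favoured by rapid intramolecular capture and by 350 nm light that the product ketone does not absorb.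

Step 20
Reactants: 31 photoadduct
Product: 34 C1 alkenyl triflate with the C8 methylidene, via silyl enol ether 32 (not isolated), via lithium enolate 33 (not isolated)
Conditions: Me3SiOTf (10 mol %), toluene, −78 to −40 °C; then MeLi, THF, 0 °C; then PhNTf2, 0 °C to rt
Reagents that add atoms: N-phenylbis(trifluoromethanesulfonimide), O=S(=O)(N(c1ccccc1)S(=O)(=O)C(F)(F)F)C(F)(F)F
Why: Lewis-acid ring opening of the donor–acceptor (2-silylmethyl)cyclobutyl ketone, the reverse of the ring-closing half of a stepwise allylsilane–enone [2+2]/Hosomi–Sakurai manifold: O-silylation triggers heterolysis of C15–C8 to the silyl enol ether and a β-silyl tertiary cation that loses Me3Si+ to give the C8=C19 methylidene, after which MeLi frees the regiodefined enolate for O-triflation, with no stereocentre formed and only the temporary ones lost.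

Step 21
Reactants: 34 alkenyl triflate
Product: 35 2,3,14-triol (11-O-TBDPS, C1 triflate)
Conditions: CF3CO2H/H2O (9:1), CH2Cl2, 0 °C, short contact
Reagents that add atoms: none
Why: Aqueous acid hydrolyses the BDA ketal and the primary silyl ether while the hindered secondary TBDPS ether and the alkenyl triflate survive, and brief exposure at 0 °C is meant to spare the 1,1-disubstituted alkene.

Step 22
Reactants: 35 triol
Product: 36 2,3-diol C14 aldehyde
Conditions: TEMPO (cat.), PhI(OAc)2, CH2Cl2, rt
Reagents that add atoms: none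
Why: Nitroxyl (TEMPO)-catalysed oxidation is selective for the primary alcohol over the secondary diol and stops at the aldehyde.

Step 23
Reactants: 36 diol aldehyde
Product: 37 2,3-diacetate C14 aldehyde
Conditions: Ac2O, pyridine, DMAP (cat.), CH2Cl2, 0 °C to rt
Reagents that add atoms: acetic anhydride, CC(=O)OC(C)=O
Why: Acetylation of both secondary alcohols (nucleophilic catalysis) installs the two acetates of the target now that no ketone remains that could eliminate the C3 acetate.

Step 24
Reactants: 37 triflate aldehyde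
Product: 38 11-O-TBDPS ether of the target
Conditions: CrCl2 (10 equiv), NiCl2 (2 mol %), DMSO/THF, 2 mM, rt
Reagents that add atoms: none
Why: Nozaki–Hiyama–Kishi reaction, in which NiCl2-catalysed oxidative addition to the alkenyl triflate, transmetalation to chromium and chemoselective addition to the aldehyde close the eleven-membered ring at C1–C14; the C14 carbinol is set under substrate control within the cyclic transition state, with the 14S alcohol expected but not assured.

Step 25
Reactants: 38 silyl ether
Product: 39 CNP0114864.2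
Conditions: HF·pyridine, pyridine/THF, 0 °C to rt
Reagents that add atoms: none
Why: Fluoride-mediated cleavage of the silyl ether under buffered acidic conditions that should neither migrate nor cleave the acetates.

**Compound list**

1 | (−)-quinic acid, (1S,3R,4S,5R)-1,3,4,5-tetrahydroxycyclohexane-1-carboxylic acid | O[C@@]1(C(O)=O)C[C@@H](O)[C@@H](O)[C@H](O)C1 | starting material
2 | methyl quinate | O[C@@]1(C(=O)OC)C[C@@H](O)[C@@H](O)[C@H](O)C1 | intermediate
3 | methyl quinate 4,5-O-[(2S,3S)-2,3-dimethoxybutane-2,3-diyl] acetal (free 1-OH and 3-OH) | O[C@@]1(C(=O)OC)C[C@@H](O)[C@H]2O[C@](C)(OC)[C@@](C)(OC)O[C@@H]2C1 | intermediate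
4 | BDA-protected 1-(hydroxymethyl)cyclohexane-1,3,4,5-tetrol (triol) | O[C@@]1(CO)C[C@@H](O)[C@H]2O[C@](C)(OC)[C@@](C)(OC)O[C@@H]2C1 | intermediate
5 | 3-hydroxycyclohexanone with the trans-4,5-diol as BDA acetal (3-OH cis to O-4) | O=C1C[C@@H](O)[C@H]2O[C@](C)(OC)[C@@](C)(OC)O[C@@H]2C1 | intermediate
6 | 3-O-mesylate of 5 | O=C1C[C@@H](OS(C)(=O)=O)[C@H]2O[C@](C)(OC)[C@@](C)(OC)O[C@@H]2C1 | intermediate
7 | (4R,5R)-4,5-dihydroxycyclohex-2-en-1-one BDA acetal | O=C1C=C[C@H]2O[C@](C)(OC)[C@@](C)(OC)O[C@@H]2C1 | intermediate
8 | 2-iodo derivative of 7 | O=C1C(I)=C[C@H]2O[C@](C)(OC)[C@@](C)(OC)O[C@@H]2C1 | intermediate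
9 | (4R,5R)-4,5-dihydroxy-2-methylcyclohex-2-en-1-one BDA acetal | O=C1C(C)=C[C@H]2O[C@](C)(OC)[C@@](C)(OC)O[C@@H]2C1 | intermediate
10 | phenyl vinyl sulfoxide (racemic) | C=CS(=O)c1ccccc1 | starting material
11 | lithium cross-conjugated dienolate of 9 | [Li+].[O-]C1=C[C@H]2O[C@](C)(OC)[C@@](C)(OC)O[C@@H]2C=C1C | intermediate
12 | 6-[2-(phenylsulfinyl)ethyl] derivative of 9 (C6 and sulfur epimers) | O=C1C(C)=C[C@H]2O[C@](C)(OC)[C@@](C)(OC)O[C@@H]2C1CCS(=O)c1ccccc1 | intermediate
13 | lithium enolate of 12 | [Li+].[O-]C1=C(CCS(=O)c2ccccc2)[C@H]2O[C@](C)(OC)[C@@](C)(OC)O[C@@H]2C=C1C | intermediate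
14 | (4R,5R,6R)-2,6-dimethyl-6-[2-(phenylsulfinyl)ethyl] enone BDA acetal (6-methyl cis to O-5; sulfur epimers) | O=C1C(C)=C[C@H]2O[C@](C)(OC)[C@@](C)(OC)O[C@@H]2[C@@]1(C)CCS(=O)c1ccccc1 | intermediate
15 | (4R,5R,6R)-6-ethenyl-4,5-dihydroxy-2,6-dimethylcyclohex-2-en-1-one BDA acetal | O=C1C(C)=C[C@H]2O[C@](C)(OC)[C@@](C)(OC)O[C@@H]2[C@@]1(C)C=C | intermediate
16 | 2,3-epoxide of 15 (epoxide diastereomers) | O=C1C2(C)OC2[C@H]3O[C@](C)(OC)[C@@](C)(OC)O[C@@H]3[C@@]1(C)C=C | intermediate
17 | (4S,5R,6R)-4-ethenyl-2,4-dimethylcyclohex-2-ene-1,5,6-triol 5,6-BDA acetal (C1 epimers) | OC1C(C)=C[C@](C)(C=C)[C@H]2O[C@](C)(OC)[C@@](C)(OC)O[C@H]12 | intermediate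
18 | pent-4-yn-1-ol | OCCCC#C | starting material
19 | pent-4-ynal | O=CCCC#C | intermediate
20 | (E)-crotylboronic acid pinacol ester | C/C=C/CB1OC(C)(C)C(C)(C)O1 | starting material
21 | (3R,4S)-3-methyloct-1-en-7-yn-4-ol | C#CCC[C@H](O)[C@H](C)C=C | intermediate
22 | tert-butyldiphenylsilyl ether of 21 | C#CCC[C@H](O[Si](c1ccccc1)(c1ccccc1)C(C)(C)C)[C@H](C)C=C | intermediate
23 | (Z)-alkenylcopper from carbocupration of 22 (Cu cis to CH2SiMe3) | [Cu]/C=C(\C[Si](C)(C)C)CC[C@H](O[Si](c1ccccc1)(c1ccccc1)C(C)(C)C)[C@H](C)C=C | intermediate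
24 | tert-butyl{[(3R,4S,7Z)-8-iodo-3-methyl-7-[(trimethylsilyl)methyl]octa-1,7-dien-4-yl]oxy}diphenylsilane | I/C=C(\C[Si](C)(C)C)CC[C@H](O[Si](c1ccccc1)(c1ccccc1)C(C)(C)C)[C@H](C)C=C | intermediate
25 | B-alkyl-9-BBN from hydroboration of the vinyl group of 24 | I/C=C(\C[Si](C)(C)C)CC[C@H](O[Si](c1ccccc1)(c1ccccc1)C(C)(C)C)[C@H](C)CCB1C2CCCC1CCC2 | intermediate
26 | (3R,4S,7Z)-4-(tert-butyldiphenylsilyloxy)-8-iodo-3-methyl-7-[(trimethylsilyl)methyl]oct-7-en-1-ol | I/C=C(\C[Si](C)(C)C)CC[C@H](O[Si](c1ccccc1)(c1ccccc1)C(C)(C)C)[C@H](C)CCO | intermediate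
27 | tert-butyldimethylsilyl ether of 26 | I/C=C(\C[Si](C)(C)C)CC[C@H](O[Si](c1ccccc1)(c1ccccc1)C(C)(C)C)[C@H](C)CCO[Si](C)(C)C(C)(C)C | intermediate
28 | B-alkyl-9-BBN from 17 (the C1 hydroxyl as its 9-BBN borinate) | C12CCCC(CCC1)B2OC1C(C)=C[C@](C)(CCB2C3CCCC2CCC3)[C@H]2O[C@](C)(OC)[C@@](C)(OC)O[C@H]12 | intermediate
29 | coupled allylic alcohol: cyclohexenol core with the C5–C14 chain, (7Z)-allylsilane, 11-OTBDPS, 14-OTBS (C1 epimers) | OC1C(C)=C[C@](C)(CC/C=C(\C[Si](C)(C)C)CC[C@H](O[Si](c2ccccc2)(c2ccccc2)C(C)(C)C)[C@H](C)CCO[Si](C)(C)C(C)(C)C)[C@H]2O[C@](C)(OC)[C@@](C)(OC)O[C@H]12 | intermediate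
30 | (4S,5R,6S)-enone with the same chain (photoreaction substrate) | O=C1C(C)=C[C@](C)(CC/C=C(\C[Si](C)(C)C)CC[C@H](O[Si](c2ccccc2)(c2ccccc2)C(C)(C)C)[C@H](C)CCO[Si](C)(C)C(C)(C)C)[C@H]2O[C@](C)(OC)[C@@](C)(OC)O[C@H]12 | intermediate
31 | photoadduct: cis-hydrindanone with a cyclobutane bridging C15 and C8 (H-16, H-7, C18 and C17 methyls on one face; C8 epimers) | O=C1[C@@]2(C)[C@H]3[C@](C)(CC[C@H]3C2(C[Si](C)(C)C)CC[C@H](O[Si](c4ccccc4)(c4ccccc4)C(C)(C)C)[C@H](C)CCO[Si](C)(C)C(C)(C)C)[C@H]2O[C@](C)(OC)[C@@](C)(OC)O[C@H]12 | intermediate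
32 | C1 trimethylsilyl enol ether with the C8=C19 methylidene | C[Si](C)(C)OC1=C(C)[C@@H]2[C@H](C(=C)CC[C@H](O[Si](c3ccccc3)(c3ccccc3)C(C)(C)C)[C@H](C)CCO[Si](C)(C)C(C)(C)C)CC[C@]2(C)[C@H]3O[C@](C)(OC)[C@@](C)(OC)O[C@H]13 | intermediate
33 | lithium enolate corresponding to 32 | [Li+].[O-]C1=C(C)[C@@H]2[C@H](C(=C)CC[C@H](O[Si](c3ccccc3)(c3ccccc3)C(C)(C)C)[C@H](C)CCO[Si](C)(C)C(C)(C)C)CC[C@]2(C)[C@H]3O[C@](C)(OC)[C@@](C)(OC)O[C@H]13 | intermediate
34 | C1 alkenyl triflate (BDA on O-2/O-3, 11-OTBDPS, 14-OTBS) | O=S(=O)(OC1=C(C)[C@@H]2[C@H](C(=C)CC[C@H](O[Si](c3ccccc3)(c3ccccc3)C(C)(C)C)[C@H](C)CCO[Si](C)(C)C(C)(C)C)CC[C@]2(C)[C@H]3O[C@](C)(OC)[C@@](C)(OC)O[C@H]13)C(F)(F)F | intermediate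
35 | 2,3,14-triol (C1 triflate, 11-OTBDPS) | O=S(=O)(OC1=C(C)[C@@H]2[C@H](C(=C)CC[C@H](O[Si](c3ccccc3)(c3ccccc3)C(C)(C)C)[C@H](C)CCO)CC[C@]2(C)[C@@H](O)[C@@H]1O)C(F)(F)F | intermediate
36 | 2,3-diol C14 aldehyde | O=S(=O)(OC1=C(C)[C@@H]2[C@H](C(=C)CC[C@H](O[Si](c3ccccc3)(c3ccccc3)C(C)(C)C)[C@H](C)CC=O)CC[C@]2(C)[C@@H](O)[C@@H]1O)C(F)(F)F | intermediate
37 | 2,3-diacetate C14 aldehyde | O=S(=O)(OC1=C(C)[C@@H]2[C@H](C(=C)CC[C@H](O[Si](c3ccccc3)(c3ccccc3)C(C)(C)C)[C@H](C)CC=O)CC[C@]2(C)[C@@H](OC(C)=O)[C@@H]1OC(C)=O)C(F)(F)F | intermediate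
38 | 11-O-tert-butyldiphenylsilyl ether of the target | C=C1CC[C@H](O[Si](c2ccccc2)(c2ccccc2)C(C)(C)C)[C@H](C)C[C@H](O)C2=C(C)[C@@H]3[C@H]1CC[C@]3(C)[C@@H](OC(C)=O)[C@@H]2OC(C)=O | intermediate
39 | CNP0114864.2, 2,3-diacetoxytrinervita-1(15),8(19)-diene-11,14-diol | C=C1CC[C@H](O)[C@H](C)C[C@H](O)C2=C(C)[C@@H]3[C@H]1CC[C@]3(C)[C@@H](OC(C)=O)[C@@H]2OC(C)=O | target

**Step count and risks**

Total steps: 25. Longest linear sequence: 19 steps (steps 1–10 and 17–25); the side chain (steps 11–16) joins at step 17.

1. Step 19 (key step). What may go wrong: hydrogen transfer within the 1,4-biradical, or lumiketone rearrangement of the excited 4,4-disubstituted enone, outruns cyclobutane closure. Fallback: the same C7–C16 bond can be closed in the ground state. From 30, a Me3SiNTf2-catalysed (from HNTf2, 5 mol %, CH2Cl2, −78 °C) intramolecular Hosomi–Sakurai conjugate addition of the allylsilane to the enone would give silyl enol ether 32 directly. This re-enters step 20 at its second stage (MeLi, then PhNTf2) and so comes back to the route at 32. It makes no compound outside the list (F0), but C7 is then set by an open transition state and a C7 epimer may have to be removed at 34.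

2. Step 20. What may go wrong: the β-silyl cation recloses or undergoes 1,2-silyl shift and five-ring closure instead of losing silicon, or the Lewis acid ionises the BDA ketal. Fallback: from 31 the ring can be opened from the silicon end. CsF (or anhydrous tetrabutylammonium difluorotriphenylsilicate) and PhNTf2 in DME would trigger an anionic Grob-type fragmentation (fluoride on silicon, C8=C19 formed, C15–C8 broken) to the cesium enolate F1, which is triflated in the same flask. The sequence comes back at 34.

3. Step 24. What may go wrong: poor facial selectivity in the addition of the alkenylchromium to the aldehyde, giving C14 epimers. Fallback: from 38 obtained as the C14 epimer mixture, Dess–Martin oxidation would give the macrocyclic enone F2. Reagent-controlled Corey–Bakshi–Shibata reduction ((R)-methyl oxazaborolidine, catecholborane, −78 °C; the alkenyl group as the large substituent) would then return the 14S alcohol, coming back at 38.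

**Further compounds**

F0 | step 19 | none | none
F1 | step 20 | cesium enolate corresponding to 33 | [Cs+].[O-]C1=C(C)[C@@H]2[C@H](C(=C)CC[C@H](O[Si](c3ccccc3)(c3ccccc3)C(C)(C)C)[C@H](C)CCO[Si](C)(C)C(C)(C)C)CC[C@]2(C)[C@H]3O[C@](C)(OC)[C@@](C)(OC)O[C@H]13
F2 | step 24 | C14 ketone (macrocyclic enone) of 38 | C=C1CC[C@H](O[Si](c2ccccc2)(c2ccccc2)C(C)(C)C)[C@H](C)CC(=O)C2=C(C)[C@@H]3[C@H]1CC[C@]3(C)[C@@H](OC(C)=O)[C@@H]2OC(C)=O
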